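Conventions used below: the oxolane is numbered O1, C2 (carries ring B), C3 (carries CH2OH), C4 (carries the ring A benzyl group), C5 (CH2). Ring A is 2,4,5-trimethoxyphenyl, ring B is 3,4,5-trimethoxyphenyl. Compound numbers 1–21 follow the order of first appearance in the steps; the full list stands after step 12.

## Analysis of the target

The target 21 is a monocyclic oxolane with three contiguous stereocentres: C2 bears ring B, C3 a hydroxymethyl group and C4 a CH2 link to ring A, while C5 is an unsubstituted CH2. Reading the SMILES gives (2R,3R,4R), with the aryl, hydroxymethyl and benzyl groups all on one face of the ring. This all-cis pattern is the most crowded arrangement, so it has to be made under kinetic control and cannot be reached or repaired by equilibration. The C2–O1 bond is a benzylic ether bond; acid can ionise it and forcing hydrogenation can cleave it. The six aryl methyl ethers make both rings electron-rich, ring A strongly so, which limits the use of strong electrophiles, Lewis acids and oxidants. The difficulty is to fix the absolute configuration with no functional group left over and then to set two further centres cis to the first. The strategy rests on the atoms around C2: C2 sits between O1 and C3, and C3 carries a one-carbon branch. An aryl alkyne gives exactly this pattern when its two carbons take up a hydroxyl oxygen and one carbon from CO. C4 then remains as the only stereocentre, and one syn addition of hydrogen relays its configuration to C2 and C3.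

## Retrosynthetic reasoning

21 to 20. The primary alcohol at C3 is taken back to a methyl ester. No skeletal bond is cut; the ester is the oxidation level in which the key step delivers the C3 branch. The forward step must reduce the ester without enolising C3.

20 to 19. The C2–H and C3–H bonds are removed to give the C2=C3 double bond of the 4,5-dihydrofuran 19. C2 and C3 are adjacent and both cis to the C4 substituent, so one syn addition from the face away from the C4 benzyl group sets both. C4 is then the only stereocentre to be carried, and it is an sp3 carbon without an acidic hydrogen. The forward step must add hydrogen to a tetrasubstituted, ester-conjugated enol ether bond with face selectivity and without cleaving the benzylic C2–O1 bond.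

19 to 18. This is the key disconnection: O1–C2 and the bond from C3 to the carboxyl carbon are cut together. The ring opens to the alkynol 18, in which the hydroxyl oxygen is the future O1 and the two alkyne carbons are C3 and C2. Cutting here removes the ring, the C3 branch and its oxidation level in one operation. A cut at C2–C3 or C3–C4 would require a stereocontrolled C–C bond formation next to the all-cis array. The forward step must achieve 5-endo oxypalladation of the alkyne and trap the resulting C3–palladium bond by carbonylation in an alcohol solvent.

18 to 15 and 16. After the silyl ether 17 is interposed to mask the hydroxyl, the bond between the alkyne and ring B is cut to the terminal alkyne 15 and the aryl iodide 16. This is the most reliable way to attach an aryl group to an alkyne, and it brings in ring B as a purchased unit late in the sequence.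

15 to 13. The terminal alkyne carbon is removed, leading back to the aldehyde 14 and then to the alcohol 13. The one-carbon homologation of an aldehyde to an alkyne lets the propargylic stereocentre be made as a simple 2-substituted 1,3-dioxygenated propane unit. In 13 the two oxygen arms differ only by the silyl group, so the forward steps must avoid silyl migration and enolisation of 14.

13 to 9. The bond from the stereocentre to the silyloxymethyl carbon is cut, via 12 and 11, back to the N-acyl oxazolidinone 9. A chelated enolate of 9 takes up a hydroxymethyl group with a predictable facial sense set by the auxiliary 7. The other conceivable cut, between C4 and its benzylic carbon, would need a benzylating agent derived from ring A, which is too prone to self-condensation to be a reliable electrophile.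

9 to 1, 2 and 7. The imide bond is cut to the acid 6 and the auxiliary 7. The acid 6 is cut at the bond between its benzylic carbon and the neighbouring CH2, leading to the aldehyde 1 and Meldrum's acid 2 through a condensation–reduction–decarboxylation sequence.

## Alternatives that were turned down

Alternative 1: The oxolane is cut at C2–C3 and C4–C5. In the forward direction 2-(3,4,5-trimethoxyphenyl)furan A1 and maleic anhydride A2 combine in a Diels–Alder reaction to the exo oxanorbornene anhydride A3.
- For: the ring is built in one step from two simple compounds. In the exo adduct both carbonyl carbons lie on the same face of the oxolane as ring B, so the all-cis relationship is present at once. On speed to the key intermediate this alternative is clearly stronger than the chosen route, which needs nine steps before its key step.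
- Against: A3 is formed from achiral partners and is racemic, so a resolution or an unproven asymmetric variant is required. Furan cycloadducts of this kind revert on heating.
- Against: most of the work lies after the key step. The two-carbon alkene bridge must be cut out, which means oxidative cleavage and removal of one carbon stub each at C2 and C5. The stub at C2 leaves through a benzylic, oxygen-stabilised radical or cation, which puts the C2 configuration at risk.
- Against: the two anhydride carbonyls must be told apart. One has to be reduced to CH2OH, and the other joined to ring A by a separate C–C bond formation and then deoxygenated.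
- Comparison: the chosen strategy gives up the fast start but reaches its key step with every carbon in place and with absolute configuration secured. It then needs only two steps to finish.

Alternative 2: The C2–C3 bond is cut. In the forward direction the vinyl diazo ester A4, under a dirhodium tetracarboxylate such as Rh2(DOSP)4 of the required handedness, forms a carbene that inserts into the benzylic ether C–H bond five atoms away and gives the benzylidene oxolane ester A5.
- For: the route is convergent and short. It forms a C–C bond and sets C2 and C3 in one catalytic event that could be enantioselective, and the activated benzylic ether C–H bond is a good insertion site. On step count and convergence it is stronger than the chosen route.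
- Against: vinyl carbenes have their own escape routes, namely closure to a cyclopropene and electrocyclisation of the diazo compound to a pyrazole. Two very electron-rich arenes offer cyclopropanation and aromatic substitution as competitors.
- Against: neither the cis selectivity nor the enantioselectivity is assured for this substitution pattern.
- Against: in A5 the C3 hydrogen is both alpha to the ester and allylic to the styrene-type double bond. Migration of that double bond into conjugation would erase C3 before the later hydrogenation can set C4.
- Comparison: the chosen strategy is longer, but its only stereocentre during the sensitive stages is the non-acidic C4. C2 and C3 appear only in the penultimate step, and every step is of a known type.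

Alternative 3: The O1–C5 bond is cut. In the forward direction the vinyl oxirane A6 rearranges under Cu(hfacac)2: the oxirane C–O bond at the future C3 breaks and the oxygen closes onto the alkene terminus, giving the 2,5-dihydrofuran A7. Hydrogenation of C3=C4 from the face away from ring B and desilylation would follow.
- For: the key step is redox-neutral and needs neither CO nor an oxidant, and C2 would come from a dependable asymmetric epoxidation. The facial bias in the final hydrogenation comes from an aryl group directly next to the double bond, which is at least as strong as the bias from the C4 benzyl group in the chosen route.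
- Against: both oxirane C–O bonds are activated. The bond that must survive is benzylic, and at the temperature of the ring expansion its ionisation would scramble C2 or lead to carbonyl products by Meinwald rearrangement.
- Against: the precursor must already contain both aryl groups, the C3 branch and a trisubstituted alkene of defined geometry, so the route to A6 is at least as long as that to 18.
- Against: the C3=C4 bond of A7 is tetrasubstituted and unactivated. Its C2–O1 bond is benzylic and allylic at once, so hydrogenolysis and double-bond migration threaten exactly the centre that carries the information.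
- Comparison: the chosen strategy stores the information at an sp3 carbon that has no ionisable bond, and it forms the C3 branch in the ring-closing step.

Key step: step 10

## Route

Step 1
Reactants: 1 2,4,5-trimethoxybenzaldehyde; 2 Meldrum's acid (2,2-dimethyl-1,3-dioxane-4,6-dione)
Product: 6 3-(2,4,5-trimethoxyphenyl)propanoic acid, via arylidene Meldrum's acid 3 (not isolated), via benzyl Meldrum's acid 4 (not isolated), via benzylmalonic acid 5 (not isolated)
Conditions: HCO2H/Et3N (5:2), 95–100 °C; then aq. HCl
Reagents that add atoms: none
Why: Knoevenagel condensation of 1 with the acidic methylene of 2, conjugate hydride transfer from formate to 3, then hydrolysis of 4 by the water of condensation and decarboxylation of 5 in the same hot medium; this is a known one-pot reductive route from aryl aldehydes to 3-arylpropanoic acids and involves no stereocentre.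

Step 2
Reactants: 6 3-(2,4,5-trimethoxyphenyl)propanoic acid; 7 (R)-4-benzyloxazolidin-2-one
Product: 9 (R)-4-benzyl-3-[3-(2,4,5-trimethoxyphenyl)propanoyl]oxazolidin-2-one, via mixed pivalic anhydride 8 (not isolated)
Conditions: PivCl, Et3N, THF, −20 °C; then LiCl, 7, −20 °C → rt
Reagents that add atoms: none
Why: Mixed-anhydride N-acylation of the oxazolidinone; the LiCl-activated auxiliary attacks the arylpropanoyl carbonyl of 8 because the pivaloyl carbonyl is shielded by its tert-butyl group.

Step 3
Reactants: 9 (R)-4-benzyl-3-[3-(2,4,5-trimethoxyphenyl)propanoyl]oxazolidin-2-one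
Product: 11 (R)-4-benzyl-3-[(S)-3-hydroxy-2-(2,4,5-trimethoxybenzyl)propanoyl]oxazolidin-2-one, via chlorotitanium enolate 10 (not isolated)
Conditions: TiCl4, i-Pr2NEt, CH2Cl2, 0 °C; then 1,3,5-trioxane, TiCl4, 0 °C; aq. NH4Cl
Reagents that add atoms: 1,3,5-trioxane, C1OCOCO1
Why: Titanium-enolate hydroxymethylation of an N-acyl oxazolidinone (Evans aldol-type addition to Lewis-acid-activated formaldehyde); soft enolisation gives the chelated Z-enolate 10, which is attacked on the face opposite the benzyl group of the (R)-auxiliary, and this sets the new centre, the future C4, as (S).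

Step 4
Reactants: 11 (R)-4-benzyl-3-[(S)-3-hydroxy-2-(2,4,5-trimethoxybenzyl)propanoyl]oxazolidin-2-one
Product: 12 (R)-4-benzyl-3-[(S)-3-(tert-butyldiphenylsilyloxy)-2-(2,4,5-trimethoxybenzyl)propanoyl]oxazolidin-2-one
Conditions: TBDPSCl, imidazole, DMF, 0 °C → rt
Reagents that add atoms: tert-butyl(chloro)diphenylsilane, CC(C)(C)[Si](Cl)(c1ccccc1)c1ccccc1
Why: Imidazole-promoted silylation of the primary hydroxyl; the bulky silyl group withstands the hydride, carbonate and amine conditions of steps 5–8 and is slow to migrate between the two oxygen arms, a shift that would racemise 13.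

Step 5
Reactants: 12 (R)-4-benzyl-3-[(S)-3-(tert-butyldiphenylsilyloxy)-2-(2,4,5-trimethoxybenzyl)propanoyl]oxazolidin-2-one
Product: 13 (R)-3-(tert-butyldiphenylsilyloxy)-2-(2,4,5-trimethoxybenzyl)propan-1-ol
Conditions: LiBH4, MeOH (1 equiv), THF, 0 °C → rt
Reagents that add atoms: none
Why: Reductive removal of the auxiliary; borohydride attacks the exocyclic imide carbonyl and reduces it through to the primary alcohol, the stereocentre is not enolised, and 7 is recovered.

Step 6
Reactants: 13 (R)-3-(tert-butyldiphenylsilyloxy)-2-(2,4,5-trimethoxybenzyl)propan-1-ol
Product: 14 (S)-3-(tert-butyldiphenylsilyloxy)-2-(2,4,5-trimethoxybenzyl)propanal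
Conditions: Dess–Martin periodinane, CH2Cl2, 0 °C → rt; used crude
Reagents that add atoms: none
Why: Dess–Martin oxidation of the primary alcohol stops at the aldehyde under nearly neutral conditions, which keeps the enolisable α-centre intact; 14 is carried on without chromatography.

Step 7
Reactants: 14 (S)-3-(tert-butyldiphenylsilyloxy)-2-(2,4,5-trimethoxybenzyl)propanal
Product: 15 (R)-tert-butyldiphenyl{[2-(2,4,5-trimethoxybenzyl)but-3-yn-1-yl]oxy}silane
Conditions: dimethyl (1-diazo-2-oxopropyl)phosphonate, K2CO3, MeOH, 0 °C → rt
Reagents that add atoms: dimethyl (1-diazo-2-oxopropyl)phosphonate, COP(=O)(OC)C(=[N+]=[N-])C(C)=O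
Why: Ohira–Bestmann (Seyferth–Gilbert) homologation; methanolysis of the reagent gives the diazomethylphosphonate anion, which adds to the aldehyde and eliminates phosphate, and loss of N2 with a 1,2-hydrogen shift gives the terminal alkyne, while carbonate at 0 °C is mild enough to keep the α-centre and the silyl ether.

Step 8
Reactants: 15 (R)-tert-butyldiphenyl{[2-(2,4,5-trimethoxybenzyl)but-3-yn-1-yl]oxy}silane; 16 5-iodo-1,2,3-trimethoxybenzene
Product: 17 (R)-tert-butyldiphenyl{[2-(2,4,5-trimethoxybenzyl)-4-(3,4,5-trimethoxyphenyl)but-3-yn-1-yl]oxy}silane
Conditions: PdCl2(PPh3)2 (3 mol %), CuI (5 mol %), Et3N, THF, rt → 45 °C, degassed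
Reagents that add atoms: none
Why: Sonogashira coupling; oxidative addition of the aryl iodide to zerovalent palladium, transmetalation of the copper acetylide and reductive elimination form the bond between the alkyne and ring B, and the propargylic centre is not acidic enough to be affected by the amine.

Step 9
Reactants: 17 (R)-tert-butyldiphenyl{[2-(2,4,5-trimethoxybenzyl)-4-(3,4,5-trimethoxyphenyl)but-3-yn-1-yl]oxy}silane
Product: 18 (R)-2-(2,4,5-trimethoxybenzyl)-4-(3,4,5-trimethoxyphenyl)but-3-yn-1-ol
Conditions: TBAF, THF, 0 °C → rt
Reagents that add atoms: none
Why: Fluoride cleavage of the silyl ether frees the primary hydroxyl that serves as the nucleophile of the key step; the internal alkyne and the aryl ethers are inert.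

Step 10
Reactants: 18 (R)-2-(2,4,5-trimethoxybenzyl)-4-(3,4,5-trimethoxyphenyl)but-3-yn-1-ol
Product: 19 methyl (R)-4-(2,4,5-trimethoxybenzyl)-2-(3,4,5-trimethoxyphenyl)-4,5-dihydrofuran-3-carboxylate
Conditions: PdCl2(MeCN)2 (5 mol %), p-benzoquinone (1.5 equiv), CO (1 atm), MeOH, 0 °C → rt
Reagents that add atoms: carbon monoxide, [C-]#[O+]; methanol, CO
Why: Divalent palladium binds the alkyne of 18 and the primary hydroxyl adds to the aryl-bearing carbon anti to the metal, giving a 3-palladio-4,5-dihydrofuran; CO inserts into the C3–Pd bond and methanol cleaves the acylpalladium to the methyl ester, releasing zerovalent palladium, which benzoquinone and the two protons set free return to the divalent state. The closest known reaction type is the palladium-catalysed oxidative cyclisation–alkoxycarbonylation of alkynols, 3-yne-1,2-diols and 2-alkynylphenols under CO, applied here to a new substrate. The single ring, the oxolane, closes in the 5-endo-dig mode through O1–C2; the 4-exo-dig alternative would give a strained oxetane, and ring B stabilises positive charge at the carbon that the oxygen attacks. No stereocentre is formed, and C4 is a spectator because it carries no acidic hydrogen and β-hydride elimination from the C3–Pd bond towards C4 would require a cyclic allene. The step needs carbonylation to outrun protonolysis of the C3–Pd bond and capture of the acylpalladium by a second alkynol; CO-saturated methanol as solvent, low temperature and the acid-consuming reoxidation by benzoquinone serve this, and the unhindered primary hydroxyl makes ring closure faster than intermolecular methoxypalladation.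

Step 11
Reactants: 19 methyl (R)-4-(2,4,5-trimethoxybenzyl)-2-(3,4,5-trimethoxyphenyl)-4,5-dihydrofuran-3-carboxylate
Product: 20 methyl (2R,3S,4R)-4-(2,4,5-trimethoxybenzyl)-2-(3,4,5-trimethoxyphenyl)oxolane-3-carboxylate
Conditions: H2 (30 bar), 5% Rh/Al2O3, EtOAc, rt
Reagents that add atoms: none
Why: Heterogeneous catalytic hydrogenation; both hydrogens are delivered syn from the catalyst surface to the face of the C2=C3 bond opposite the C4 benzyl group, so ring B at C2 and the ester at C3 end up cis to each other and to the benzyl group (C2 R, C3 S), and Rh/Al2O3 is chosen because it reduces hindered enol ether bonds with less benzylic C–O hydrogenolysis than palladium.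

Step 12
Reactants: 20 methyl (2R,3S,4R)-4-(2,4,5-trimethoxybenzyl)-2-(3,4,5-trimethoxyphenyl)oxolane-3-carboxylate
Product: 21 [(2R,3R,4R)-4-(2,4,5-trimethoxybenzyl)-2-(3,4,5-trimethoxyphenyl)oxolan-3-yl]methanol
Conditions: LiAlH4, THF, −20 → 0 °C; Rochelle salt work-up
Reagents that add atoms: none
Why: Hydride reduction of the methyl ester to the primary alcohol at low temperature, where reduction is faster than enolisation at C3; no stereocentre is changed, and the C3 descriptor becomes R only through the change in substituent priority.

## Compound list

1 | 2,4,5-trimethoxybenzaldehyde | COc1cc(OC)c(OC)cc1C=O | starting material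
2 | Meldrum's acid (2,2-dimethyl-1,3-dioxane-4,6-dione) | CC1(C)OC(=O)CC(=O)O1 | starting material
3 | 2,2-dimethyl-5-(2,4,5-trimethoxybenzylidene)-1,3-dioxane-4,6-dione | COc1cc(OC)c(OC)cc1C=C1C(=O)OC(C)(C)OC1=O | intermediate (not isolated)
4 | 2,2-dimethyl-5-(2,4,5-trimethoxybenzyl)-1,3-dioxane-4,6-dione | COc1cc(OC)c(OC)cc1CC1C(=O)OC(C)(C)OC1=O | intermediate (not isolated)
5 | 2-(2,4,5-trimethoxybenzyl)malonic acid | COc1cc(OC)c(OC)cc1CC(C(=O)O)C(=O)O | intermediate (not isolated)
6 | 3-(2,4,5-trimethoxyphenyl)propanoic acid | COc1cc(OC)c(OC)cc1CCC(=O)O | intermediate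
7 | (R)-4-benzyloxazolidin-2-one | O=C1N[C@H](Cc2ccccc2)CO1 | starting material
8 | 3-(2,4,5-trimethoxyphenyl)propanoic pivalic anhydride | COc1cc(OC)c(OC)cc1CCC(=O)OC(=O)C(C)(C)C | intermediate (not isolated)
9 | (R)-4-benzyl-3-[3-(2,4,5-trimethoxyphenyl)propanoyl]oxazolidin-2-one | COc1cc(OC)c(OC)cc1CCC(=O)N1[C@H](Cc2ccccc2)COC1=O | intermediate
10 | trichlorotitanium (Z)-enolate of 9 | COc1cc(OC)c(OC)cc1C/C=C(\O[Ti](Cl)(Cl)Cl)N1[C@H](Cc2ccccc2)COC1=O | intermediate (not isolated)
11 | (R)-4-benzyl-3-[(S)-3-hydroxy-2-(2,4,5-trimethoxybenzyl)propanoyl]oxazolidin-2-one | COc1cc(OC)c(OC)cc1C[C@@H](CO)C(=O)N1[C@H](Cc2ccccc2)COC1=O | intermediate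
12 | (R)-4-benzyl-3-[(S)-3-(tert-butyldiphenylsilyloxy)-2-(2,4,5-trimethoxybenzyl)propanoyl]oxazolidin-2-one | COc1cc(OC)c(OC)cc1C[C@@H](CO[Si](c2ccccc2)(c2ccccc2)C(C)(C)C)C(=O)N1[C@H](Cc2ccccc2)COC1=O | intermediate
13 | (R)-3-(tert-butyldiphenylsilyloxy)-2-(2,4,5-trimethoxybenzyl)propan-1-ol | COc1cc(OC)c(OC)cc1C[C@@H](CO[Si](c2ccccc2)(c2ccccc2)C(C)(C)C)CO | intermediate
14 | (S)-3-(tert-butyldiphenylsilyloxy)-2-(2,4,5-trimethoxybenzyl)propanal | COc1cc(OC)c(OC)cc1C[C@@H](CO[Si](c2ccccc2)(c2ccccc2)C(C)(C)C)C=O | intermediate
15 | (R)-tert-butyldiphenyl{[2-(2,4,5-trimethoxybenzyl)but-3-yn-1-yl]oxy}silane | COc1cc(OC)c(OC)cc1C[C@@H](CO[Si](c2ccccc2)(c2ccccc2)C(C)(C)C)C#C | intermediate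
16 | 5-iodo-1,2,3-trimethoxybenzene | COc1cc(I)cc(OC)c1OC | starting material
17 | (R)-tert-butyldiphenyl{[2-(2,4,5-trimethoxybenzyl)-4-(3,4,5-trimethoxyphenyl)but-3-yn-1-yl]oxy}silane | COc1cc(OC)c(OC)cc1C[C@@H](CO[Si](c2ccccc2)(c2ccccc2)C(C)(C)C)C#Cc1cc(OC)c(OC)c(OC)c1 | intermediate
18 | (R)-2-(2,4,5-trimethoxybenzyl)-4-(3,4,5-trimethoxyphenyl)but-3-yn-1-ol | COc1cc(OC)c(OC)cc1C[C@@H](CO)C#Cc1cc(OC)c(OC)c(OC)c1 | intermediate
19 | methyl (R)-4-(2,4,5-trimethoxybenzyl)-2-(3,4,5-trimethoxyphenyl)-4,5-dihydrofuran-3-carboxylate | COc1cc(OC)c(OC)cc1C[C@H]1COC(c2cc(OC)c(OC)c(OC)c2)=C1C(=O)OC | intermediate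
20 | methyl (2R,3S,4R)-4-(2,4,5-trimethoxybenzyl)-2-(3,4,5-trimethoxyphenyl)oxolane-3-carboxylate (all-cis) | COc1cc(OC)c(OC)cc1C[C@H]1CO[C@@H](c2cc(OC)c(OC)c(OC)c2)[C@H]1C(=O)OC | intermediate
21 | [(2R,3R,4R)-4-(2,4,5-trimethoxybenzyl)-2-(3,4,5-trimethoxyphenyl)oxolan-3-yl]methanol (all-cis) | COc1cc(OC)c(OC)cc1C[C@H]1CO[C@@H](c2cc(OC)c(OC)c(OC)c2)[C@H]1CO | target

## Step count and uncertain steps

Total step count: 12. Longest linear sequence: 12 steps (1 to 21); the auxiliary 7 and the iodide 16 are purchased and enter at steps 2 and 8.

Step 10 (key step). The most likely failure is protonolysis of the C3–palladium bond before CO inserts. This amounts to a cycloisomerisation, followed by addition of methanol across the new enol ether. It is plausible because 5-endo closure onto an internal alkyne is slow and CO at 1 atm is dilute. Capture of the acylpalladium by a second alkynol, and carbonylation of the hydroxyl ahead of cyclisation, are further diversions. The fallback sets out from 18 and comes back at 19 by separating the two bond formations. A 5-endo-dig iodocyclisation (I2, NaHCO3, MeCN, 0 °C) should give (S)-3-iodo-4-(2,4,5-trimethoxybenzyl)-2-(3,4,5-trimethoxyphenyl)-4,5-dihydrofuran F1. Methoxycarbonylation of this vinyl iodide under zerovalent palladium catalysis (Pd(OAc)2, dppf, CO, MeOH, Et3N, DMF, 60 °C) should then give 19.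

Step 3. Lewis-acid-activated formaldehyde may attack the electron-rich ring A in a Friedel–Crafts sense, and the methoxy groups may sequester TiCl4 so that enolisation stays incomplete. The fallback sets out from 1 and comes back at 13; it replaces the auxiliary by an enzymatic desymmetrisation.
- Knoevenagel condensation of 1 with diethyl malonate (piperidine, AcOH, toluene, reflux) should give diethyl 2-(2,4,5-trimethoxybenzylidene)malonate F2.
- Hydrogenation (H2, Pd/C, EtOAc) should give diethyl 2-(2,4,5-trimethoxybenzyl)malonate F3, and LiAlH4 the prochiral 2-(2,4,5-trimethoxybenzyl)propane-1,3-diol F4.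
- A lipase then differentiates the two arms to give (S)-3-hydroxy-2-(2,4,5-trimethoxybenzyl)propyl acetate F5. This is done by acetylation of F4 with vinyl acetate or, should the enzyme acylate the other arm, by hydrolysis of 2-(2,4,5-trimethoxybenzyl)propane-1,3-diyl diacetate F6 (from F4 with Ac2O, pyridine). The two modes expose opposite arms.
- Silylation of the free arm (TBDPSCl, imidazole) gives (R)-3-(tert-butyldiphenylsilyloxy)-2-(2,4,5-trimethoxybenzyl)propyl acetate F7, and methanolysis of the acetate (K2CO3, MeOH, 0 °C) returns to 13.

Step 7. The α-stereocentre of 14 may epimerise, or silanolate may be lost by β-elimination, under carbonate in methanol before the aldehyde is consumed. The fallback sets out from 14 and comes back at 15 by a Corey–Fuchs sequence. CBr4 and PPh3 (CH2Cl2, 0 °C) should give (R)-tert-butyl{[4,4-dibromo-2-(2,4,5-trimethoxybenzyl)but-3-en-1-yl]oxy}diphenylsilane F8, which no longer has a hydrogen alpha to a carbonyl. n-BuLi (THF, −78 °C), then water, should give 15.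

Step 11. Reduction of the tetrasubstituted, ester-conjugated double bond may be slow. Under forcing pressure, hydrogenolysis of the benzylic C2–O1 bond of the product or partial saturation of the arenes could then compete, and face selectivity could be incomplete. The fallback sets out from 19 and comes back at 21, bypassing 20, by inverting the order of the two reductions. DIBAL-H (CH2Cl2, −78 °C) should give [(R)-4-(2,4,5-trimethoxybenzyl)-2-(3,4,5-trimethoxyphenyl)-4,5-dihydrofuran-3-yl]methanol F9. Its double bond is an ordinary electron-rich enol ether and should take up hydrogen at low pressure (Raney nickel or Rh/Al2O3, EtOAc, trace Et3N), again from the face away from the C4 benzyl group. This order also avoids an epimerisable ester at C3.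

## Further compounds

F1 | step 10 | (S)-3-iodo-4-(2,4,5-trimethoxybenzyl)-2-(3,4,5-trimethoxyphenyl)-4,5-dihydrofuran | COc1cc(OC)c(OC)cc1C[C@H]1COC(c2cc(OC)c(OC)c(OC)c2)=C1I
F2 | step 3 | diethyl 2-(2,4,5-trimethoxybenzylidene)malonate | CCOC(=O)C(=Cc1cc(OC)c(OC)cc1OC)C(=O)OCC
F3 | step 3 | diethyl 2-(2,4,5-trimethoxybenzyl)malonate | CCOC(=O)C(Cc1cc(OC)c(OC)cc1OC)C(=O)OCC
F4 | step 3 | 2-(2,4,5-trimethoxybenzyl)propane-1,3-diol | COc1cc(OC)c(OC)cc1CC(CO)CO
F5 | step 3 | (S)-3-hydroxy-2-(2,4,5-trimethoxybenzyl)propyl acetate | COc1cc(OC)c(OC)cc1C[C@@H](CO)COC(C)=O
F6 | step 3 | 2-(2,4,5-trimethoxybenzyl)propane-1,3-diyl diacetate | COc1cc(OC)c(OC)cc1CC(COC(C)=O)COC(C)=O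
F7 | step 3 | (R)-3-(tert-butyldiphenylsilyloxy)-2-(2,4,5-trimethoxybenzyl)propyl acetate | COc1cc(OC)c(OC)cc1C[C@@H](CO[Si](c2ccccc2)(c2ccccc2)C(C)(C)C)COC(C)=O
F8 | step 7 | (R)-tert-butyl{[4,4-dibromo-2-(2,4,5-trimethoxybenzyl)but-3-en-1-yl]oxy}diphenylsilane | COc1cc(OC)c(OC)cc1C[C@@H](CO[Si](c2ccccc2)(c2ccccc2)C(C)(C)C)C=C(Br)Br
F9 | step 11 | [(R)-4-(2,4,5-trimethoxybenzyl)-2-(3,4,5-trimethoxyphenyl)-4,5-dihydrofuran-3-yl]methanol | COc1cc(OC)c(OC)cc1C[C@H]1COC(c2cc(OC)c(OC)c(OC)c2)=C1CO
A1 | alternative 1 | 2-(3,4,5-trimethoxyphenyl)furan | COc1cc(-c2ccco2)cc(OC)c1OC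
A2 | alternative 1 | maleic anhydride | O=C1OC(=O)C=C1
A3 | alternative 1 | exo-1-(3,4,5-trimethoxyphenyl)-7-oxabicyclo[2.2.1]hept-5-ene-2,3-dicarboxylic anhydride | O=C1OC(=O)[C@@H]2[C@H]1[C@@]1(c3cc(OC)c(OC)c(OC)c3)C=C[C@@H]2O1
A4 | alternative 2 | methyl (Z)-2-diazo-3-{[(3,4,5-trimethoxybenzyl)oxy]methyl}-4-(2,4,5-trimethoxyphenyl)but-3-enoate | COC(=O)C(=[N+]=[N-])/C(COCc1cc(OC)c(OC)c(OC)c1)=C/c1cc(OC)c(OC)cc1OC
A5 | alternative 2 | methyl cis-2-(3,4,5-trimethoxyphenyl)-4-[(Z)-2,4,5-trimethoxybenzylidene]oxolane-3-carboxylate | COc1cc(OC)c(OC)cc1/C=C1\CO[C@@H](c2cc(OC)c(OC)c(OC)c2)[C@H]1C(=O)OC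
A6 | alternative 3 | tert-butyldimethyl{[3-(3,4,5-trimethoxyphenyl)-2-[3-(2,4,5-trimethoxyphenyl)prop-1-en-2-yl]oxiran-2-yl]methoxy}silane, aryl-bearing carbon configured as C2 of the target, aryl trans to the silyloxymethyl group | CC(C)(C)[Si](C)(C)OC[C@]1(C(=C)Cc2cc(OC)c(OC)cc2OC)O[C@H]1c1cc(OC)c(OC)c(OC)c1
A7 | alternative 3 | 3-(tert-butyldimethylsilyloxymethyl)-4-(2,4,5-trimethoxybenzyl)-2-(3,4,5-trimethoxyphenyl)-2,5-dihydrofuran, C2 configured as in the target | COc1cc(OC)c(OC)cc1CC1=C(CO[Si](C)(C)C(C)(C)C)[C@H](c2cc(OC)c(OC)c(OC)c2)OC1
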